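Ring A is treated as a polyketide chain folded back on itself: its oxygen-bearing carbons C2', C4' and C6' are the former carbonyl carbons of a p-coumaroyl triacetate chain, and C1', the prenylated C3' and C5' are the former methylenes. The route therefore cuts the C1'–C2' bond. A 4-methoxy-3-prenyl-2-pyrone with the 2-oxo-4-arylbut-3-enyl chain at C6 is opened by Mg(OMe)2 to an enol-ether-masked triketo ester, whose diketone methylene closes ring A by Claisen condensation in the same flask. The medium also removes the aryl silyl ether of ring B, so no separate deprotection follows.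

Key step: step 5

Remark: the enol ether of the ring-opened ester has the (2E) configuration by the sequence rules (ester above the prenyl methylene at C2, methoxyl above C4 at C3, ester and C4 cis as in the pyrone); compound 12 is drawn so.

Remark: the ring B phenol is carried as a tert-butyldimethylsilyl ether, which methoxide cleaves during ring formation, so the finished prenylated 2',6'-dihydroxychalcone never meets acid (risk of chromane and flavanone closure); 5 and 6 are taken as catalogue reagents.

Step 1
Reactants: 1 triacetic acid lactone (4-hydroxy-6-methyl-2H-pyran-2-one); 2 prenyl acetate (3-methylbut-2-en-1-yl acetate)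
Product: 3 4-hydroxy-6-methyl-3-(3-methylbut-2-en-1-yl)-2H-pyran-2-one
Conditions: Pd(PPh3)4 (3 mol %), Et3N (1.2 equiv), THF, 50 °C; 1 in excess (1.5 equiv)
Reagents that add atoms: none
Why: Tsuji–Trost allylation, in which zerovalent palladium ionizes 2 to the 1,1-dimethylallyl palladium cation and the soft pyronate of the strongly acidic 1 should attack its unsubstituted terminus through C3; any O-prenyl ether is re-ionized and funnelled to the C-alkylated enol, and the excess of 1 holds back a second allylation.

Step 2
Reactants: 3 4-hydroxy-6-methyl-3-(3-methylbut-2-en-1-yl)-2H-pyran-2-one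
Product: 4 4-methoxy-6-methyl-3-(3-methylbut-2-en-1-yl)-2H-pyran-2-one
Conditions: Me2SO4, K2CO3, acetone, 56 °C
Reagents that add atoms: dimethyl sulfate, COS(=O)(=O)OC
Why: Williamson-type O-methylation of the vinylogous acid with a hard electrophile under K2CO3 in acetone, the standard conditions that turn 4-hydroxy-2-pyrones into 4-methoxy-2-pyrones in preference to 2-methoxy-4-pyranones or C3-methylated diones.

Step 3
Reactants: 5 4-[(tert-butyldimethylsilyl)oxy]benzaldehyde; 6 diethyl {2-[methoxy(methyl)amino]-2-oxoethyl}phosphonate
Product: 7 (2E)-3-{4-[(tert-butyldimethylsilyl)oxy]phenyl}-N-methoxy-N-methylprop-2-enamide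
Conditions: NaH, THF, 0 °C; then 5, 0 → 25 °C
Reagents that add atoms: none
Why: Horner–Wadsworth–Emmons olefination with a stabilized phosphonoacetamide anion should give the (E)-alkene through the reversible, thermodynamically controlled addition, and the aryl silyl ether is inert to the phosphonate anion in THF.

Step 4
Reactants: 4 4-methoxy-6-methyl-3-(3-methylbut-2-en-1-yl)-2H-pyran-2-one; 7 (2E)-3-{4-[(tert-butyldimethylsilyl)oxy]phenyl}-N-methoxy-N-methylprop-2-enamide
Product: 10 6-[(E)-4-{4-[(tert-butyldimethylsilyl)oxy]phenyl}-2-oxobut-3-en-1-yl]-4-methoxy-3-(3-methylbut-2-en-1-yl)-2H-pyran-2-one, via lithiated pyrone 8 (not isolated), via lithium hemiaminal adduct 9 (not isolated)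
Conditions: 4 (2 equiv), LiN(iPr)2 (LDA, 2 equiv), THF, −78 °C; then 7 (1 equiv), −78 → −30 °C; sat. aq NH4Cl
Reagents that add atoms: none
Why: LiN(iPr)2 deprotonates the C6 methyl (C3 is blocked by the prenyl group) to the extended enolate 8, which should add through its terminal carbon to the amide carbonyl in a Weinreb ketone synthesis; the N-methoxy chelate 9, whose transient carbinol centre is formed without control and erased on collapse, holds until the quench, so the more acidic ketone is not set free in the presence of base and the surplus of 4 is recovered.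

Step 5
Reactants: 10 6-[(E)-4-{4-[(tert-butyldimethylsilyl)oxy]phenyl}-2-oxobut-3-en-1-yl]-4-methoxy-3-(3-methylbut-2-en-1-yl)-2H-pyran-2-one
Product: 13 xanthogalenol ((2E)-1-[2,6-dihydroxy-4-methoxy-3-(3-methylbut-2-en-1-yl)phenyl]-3-(4-hydroxyphenyl)prop-2-en-1-one), via phenol pyrone 11 (not isolated), via open-chain ester 12 (not isolated)
Conditions: Mg(OMe)2 (10 equiv, from Mg and MeOH), MeOH, 65 °C, Ar; then ice-cold 1 M HCl to pH 4
Reagents that add atoms: none
Why: Methoxide first cleaves the electron-poor aryl silyl ether at silicon to give phenoxide 11 and then adds to the lactone carbonyl C2, opening the pyrone to the magnesium-chelated enolate of ester 12, a tetraketide whose C3 carbonyl is masked as a (2E) methyl enol ether. The C6 methylene between the C5 and C7 ketones attacks the ester carbonyl C1, methoxide leaves and tautomerization aromatizes the ring, so the C1'–C2' bond and ring A form in one operation and no stereocenter is created. The closest known reaction type is the Mg(OMe)2-mediated recyclization of 4-methoxy-6-(2-oxoalkyl)-2-pyrones and of 3,5,7-triketo esters to acylphloroglucinols, a biomimetic Claisen (Dieckmann-type) condensation. Ring A closes in the 6-exo-trig mode, the enolate carbon adding to an ester carbonyl that lies outside the new ring. The step needs C-acylation to beat closure through the enol oxygen to a 4-pyranone and return to the lactone: the tetrasubstituted enol ether inherited from the pyrone keeps the ester and the C4–C7 chain on the same side and leaves no carbanion at C2 for an aldol fold, the magnesium chelate of the 5,7-diketonate holds the nucleophilic carbon against the ester, and the aromatic magnesium phenoxide is the thermodynamic sink. The ring B phenoxide formed at the outset also dampens the enone, which guards against methoxide addition and flavanone closure in the basic medium.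

Compound list
1 | triacetic acid lactone (4-hydroxy-6-methyl-2H-pyran-2-one) | Cc1cc(O)cc(=O)o1 | starting material
2 | prenyl acetate (3-methylbut-2-en-1-yl acetate) | CC(=O)OCC=C(C)C | starting material
3 | 4-hydroxy-6-methyl-3-(3-methylbut-2-en-1-yl)-2H-pyran-2-one | Cc1cc(O)c(CC=C(C)C)c(=O)o1 | intermediate
4 | 4-methoxy-6-methyl-3-(3-methylbut-2-en-1-yl)-2H-pyran-2-one | COc1cc(C)oc(=O)c1CC=C(C)C | intermediate
5 | 4-[(tert-butyldimethylsilyl)oxy]benzaldehyde | CC(C)(C)[Si](C)(C)Oc1ccc(C=O)cc1 | starting material
6 | diethyl {2-[methoxy(methyl)amino]-2-oxoethyl}phosphonate | CCOP(=O)(CC(=O)N(C)OC)OCC | starting material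
7 | (2E)-3-{4-[(tert-butyldimethylsilyl)oxy]phenyl}-N-methoxy-N-methylprop-2-enamide | CON(C)C(=O)/C=C/c1ccc(O[Si](C)(C)C(C)(C)C)cc1 | intermediate
8 | lithiated pyrone: lithium trienolate of 4, drawn as 6-(lithiomethyl)-4-methoxy-3-(3-methylbut-2-en-1-yl)-2H-pyran-2-one; formed in the flask | [Li]Cc1cc(OC)c(CC=C(C)C)c(=O)o1 | intermediate
9 | lithium hemiaminal adduct: lithium alkoxide from addition of 8 to the amide carbonyl of 7, racemic at the carbinol carbon; formed in the flask | COc1cc(CC(O[Li])(N(C)OC)/C=C/c2ccc(O[Si](C)(C)C(C)(C)C)cc2)oc(=O)c1CC=C(C)C | intermediate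
10 | 6-[(E)-4-{4-[(tert-butyldimethylsilyl)oxy]phenyl}-2-oxobut-3-en-1-yl]-4-methoxy-3-(3-methylbut-2-en-1-yl)-2H-pyran-2-one | COc1cc(CC(=O)/C=C/c2ccc(O[Si](C)(C)C(C)(C)C)cc2)oc(=O)c1CC=C(C)C | intermediate
11 | phenol pyrone: 6-[(E)-4-(4-hydroxyphenyl)-2-oxobut-3-en-1-yl]-4-methoxy-3-(3-methylbut-2-en-1-yl)-2H-pyran-2-one, present as its phenoxide; formed in the flask | COc1cc(CC(=O)/C=C/c2ccc(O)cc2)oc(=O)c1CC=C(C)C | intermediate
12 | open-chain ester: methyl (2E,8E)-9-(4-hydroxyphenyl)-3-methoxy-2-(3-methylbut-2-en-1-yl)-5,7-dioxonona-2,8-dienoate, present as its magnesium enolate and phenoxide; formed in the flask | COC(=O)/C(CC=C(C)C)=C(/OC)CC(=O)CC(=O)/C=C/c1ccc(O)cc1 | intermediate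
13 | xanthogalenol, (2E)-1-[2,6-dihydroxy-4-methoxy-3-(3-methylbut-2-en-1-yl)phenyl]-3-(4-hydroxyphenyl)prop-2-en-1-one | COc1cc(O)c(C(=O)/C=C/c2ccc(O)cc2)c(O)c1CC=C(C)C | target

Total step count: 5
Longest linear sequence: 4 steps (steps 1, 2, 4 and 5)

Steps most likely to fail

Step 5. The lactone may resist methoxide, because the deprotonated side chain pushes charge into the ring and the C3 prenyl screens C2. The opened ester may also close back through oxygen faster than through carbon. The fallback separates ring opening from chain extension. It sets out from 4, which as a simple, non-enolized pyrone should be opened by Mg(OMe)2 in refluxing methanol to methyl (2E)-3-methoxy-2-(3-methylbut-2-en-1-yl)-5-oxohex-2-enoate F1. The dianion of F1 (LiN(iPr)2, 2.2 equiv, THF, −78 °C) is acylated at the terminal methyl carbon with 7 to give methyl (2E,8E)-9-{4-[(tert-butyldimethylsilyl)oxy]phenyl}-3-methoxy-2-(3-methylbut-2-en-1-yl)-5,7-dioxonona-2,8-dienoate F2. Exposure of F2 to Mg(OMe)2 in methanol should then effect the Claisen closure and the desilylation, and the route is rejoined at 13.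

Step 4. The delocalized anion may add in a conjugate sense to the cinnamoyl unit instead of attacking the amide carbonyl, or early collapse of the adduct may let the acidic product quench the nucleophile and stall conversion. The fallback replaces the acylation by an aldol addition and an oxidation. It sets out from 7, which iBu2AlH (THF, −78 °C) should reduce to (2E)-3-{4-[(tert-butyldimethylsilyl)oxy]phenyl}prop-2-enal F3. Anion 8, made from 4 as before, adds to the aldehyde carbonyl at −78 °C to give racemic 6-[(E)-4-{4-[(tert-butyldimethylsilyl)oxy]phenyl}-2-hydroxybut-3-en-1-yl]-4-methoxy-3-(3-methylbut-2-en-1-yl)-2H-pyran-2-one F4. MnO2 in CH2Cl2 should oxidize this allylic alcohol to the ketone, rejoining the route at 10.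

Step 1. Attack at the tertiary terminus of the allyl palladium intermediate (reverse prenylation), a second allylation at C3, or ring closure of the prenyl group onto the C4 hydroxyl during work-up may erode the yield. The fallback installs an allyl group, whose two termini are identical, and builds the prenyl terminus by cross-metathesis once the hydroxyl is capped. It sets out from 1, which with allyl acetate, Pd(PPh3)4 and Et3N in THF should give 4-hydroxy-6-methyl-3-(prop-2-en-1-yl)-2H-pyran-2-one F5. Me2SO4 and K2CO3 in acetone convert F5 into 4-methoxy-6-methyl-3-(prop-2-en-1-yl)-2H-pyran-2-one F6. Cross-metathesis of F6 with an excess of 2-methylbut-2-ene under the second-generation Grubbs catalyst (CH2Cl2, 40 °C) turns the allyl into the prenyl group and rejoins the route at 4.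

Further compounds
F1 | step 5 | methyl (2E)-3-methoxy-2-(3-methylbut-2-en-1-yl)-5-oxohex-2-enoate | COC(=O)/C(CC=C(C)C)=C(/OC)CC(C)=O
F2 | step 5 | methyl (2E,8E)-9-{4-[(tert-butyldimethylsilyl)oxy]phenyl}-3-methoxy-2-(3-methylbut-2-en-1-yl)-5,7-dioxonona-2,8-dienoate | COC(=O)/C(CC=C(C)C)=C(/OC)CC(=O)CC(=O)/C=C/c1ccc(O[Si](C)(C)C(C)(C)C)cc1
F3 | step 4 | (2E)-3-{4-[(tert-butyldimethylsilyl)oxy]phenyl}prop-2-enal | O=C/C=C/c1ccc(O[Si](C)(C)C(C)(C)C)cc1
F4 | step 4 | 6-[(E)-4-{4-[(tert-butyldimethylsilyl)oxy]phenyl}-2-hydroxybut-3-en-1-yl]-4-methoxy-3-(3-methylbut-2-en-1-yl)-2H-pyran-2-one (racemic) | COc1cc(CC(O)/C=C/c2ccc(O[Si](C)(C)C(C)(C)C)cc2)oc(=O)c1CC=C(C)C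
F5 | step 1 | 4-hydroxy-6-methyl-3-(prop-2-en-1-yl)-2H-pyran-2-one | Cc1cc(O)c(CC=C)c(=O)o1
F6 | step 1 | 4-methoxy-6-methyl-3-(prop-2-en-1-yl)-2H-pyran-2-one | COc1cc(C)oc(=O)c1CC=C
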